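## Analysis of the target

The target is a roof-shaped bis-naphthalenoid in which two chlorinated, peri-oxygenated halves are joined through a dioxabicyclo[3.2.1]octane: the ketal carbon C1 of the keto half carries an aryl ether oxygen to C8′ and a bridging oxygen to C1′, and C1′ is bonded directly to the aryl carbon C8 (unprimed locants for the half with the C4 ketone, primed locants for the half with the C4′ carbinol). This gives a five-membered ring (C1, O, C1′, C8, C8a) and a six-membered dioxin ring (C1, O, C8′, C8a′, C1′, O) that share the bridging oxygen. There are seven stereocentres: the bridgeheads C1 and C1′, whose relative configuration is fixed by the bicycle, the cis-epoxides C2–C3 and C2′–C3′, and the carbinol C4′. Both epoxides lie on the face of their ring that carries the bridging oxygen (the convex face of the roof), whereas the C4′ hydroxyl lies on the other face of the lower ring, syn to C8 and trans to the lower epoxide. Sensitive functions are the two epoxides (one an epoxy ketone), the trans epoxy alcohol (prone to base-induced epoxide migration), the mixed aryl–alkyl ketal, and two chlorophenols, one of them para to an ether oxygen and easily oxidised. The difficulties are the fully substituted C1′ as a single enantiomer, the different oxidation levels of the two halves, the placement of the two chlorines, and the fact that every precursor of the lower ring is a 1,4-dihydronaphthalene with a leaving group on C1′ and a hydrogen on C4′, one elimination away from a naphthalene. The strategy rests on the lower carbocycle C1′–C2′–C3′–C4′–C4a′–C8a′: it has oxygen on C1′ and on C4′, the unit C2′–C3′ between them, and a para-dioxygenated chloroarene (C5′–O, C8′–O) fused at C4a′–C8a′, which is the imprint of a Diels–Alder reaction of a 1,4-dioxygenated diene with chlorobenzoquinone; because C1′ also carries C8, the diene is the dienol ether of an alkylidene phthalide whose lactone carbonyl is the future C1.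

## Retrosynthetic reasoning

**26 to 25.** The three O–H bonds are traced back to O–Si bonds. The phenols and the C4′ hydroxyl cannot be carried free: the para-alkoxyphenol is oxidised by peroxides and a free C4′–OH would direct epoxidation to the wrong face. Silicon on all three oxygens allows one buffered fluoride step at the end, with no acid near the epoxides.

**25 to 24.** The two C–O bonds of the upper epoxide are cut to give the enone. C2 is the β-carbon of an aryl enone, so a peroxide anion is the right oxidant. The forward step has to attack the convex face, which the aryl ether unit on the other face should ensure.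

**24 to 22.** The C4–C4a bond is cut, giving a C4a aryl anion and a (Z)-acrylate on C1. An acid-promoted acylation is not an option here: the substrate holds a bridged ketal, an epoxide and a benzylic silyl ether, and the arene is chlorinated. The anionic version needs a bromine on C4a, which is therefore carried from the first aromatic intermediate as a spectator.

**22 to 21 to 20.** The (Z)-alkene comes from the alkynoate 21 by cis semi-hydrogenation. The lower epoxide of 21 comes from the alkene of 20. The epoxide is placed here, once the roof shape exists and before any organolithium is used, because it removes the 1,4-dihydronaphthalene that could aromatise.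

**20 to 19 to 18 to 15 + 16.** The silyl group on C5′–O is removed retrosynthetically. Then the C1–O(C8′) ketal bond and the C1–C2 bond are cut: C1 is the lactone carbonyl of 15 and C2–C4 come from the propiolate ortho ester 16. Adding the acetylide before any phenol is protected lets the ketalisation choose C8′–OH itself, so the two phenols of 15 never have to be told apart by a reagent.

**15 to 12 + 13.** This is the key disconnection. The bonds C1′–C8a′ and C4′–C4a′ are cut, which opens the lower carbocycle and returns the chloroarene to 2-chloro-1,4-benzoquinone 13 and the rest to diene 12. It is made here because it is the only cut that produces the quaternary C1′ and the C4′ carbinol together, with their relative configuration encoded in the diene geometry and the absolute configuration left to a catalyst. The silyl ether on C5–O and the bromine on C4a of 12 are spectators for later steps.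

**12 to 11 to 6 + 8.** The O–Si bond of the dienol ether is cut to give enal 11, whose γ-hydrogen is the acidic phthalide C–H. Starting from the conjugated enal fixes the (E)-enol ether. The C1′–C2′ bond is then cut to the phthalide 6 and the three-carbon aldehyde 8.

**6 to 5 to 4 to 3 to 1 + 2.** The silyl ether, the bromine and the free phenol are removed in turn, and the lactone CH2 is cut from the arene. The methyl ether 1 is chosen as the source because a methoxy group directs the one-carbon electrophile cleanly para. The bromine is introduced when the phenol has only one open ortho position.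

## Alternatives that were turned down

**Alternative 1:** Here the two ketal C–O bonds are disconnected to the C1/C1′ endoperoxide A2, in which C1 is still bonded to C8′. In the forward step acid cleaves the O–O bond, C8′ shifts from C1 to oxygen, and the C1′ oxygen captures the oxocarbenium ion at C1, giving the bis-enone A1.
- In its favour: the whole dioxabicyclo[3.2.1]octane appears in one step from a symmetric precursor, and the route would be far shorter than the chosen one.
- Against it: A1 has neither chlorine and carries two ketones, so two chlorinations and a site- and face-selective reduction of only the C4′ carbonyl remain. At C1 of A2 three groups can migrate (C8′, C8a, the vinyl carbon C2) and only one leads to A1. The electron-poor peroxide can also fragment by a Kornblum–DeLaMare pathway.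
- Decisive point: A2 is chiral but would come from a flat precursor and oxygen, so the alternative has no source of absolute configuration.
- Comparison: it is stronger on step economy. The chosen strategy offers instead absolute control from a catalyst, chlorines bought in place, and the C4/C4′ oxidation levels differentiated from the outset.

**Alternative 2:** Here the bonds C1′–O, C1′–C8 and C1–C8a are disconnected to the quinone diazide A4, which carries an acrylate ester on the C8′ oxygen, and the aryne precursor A5. In the forward step a divalent rhodium carboxylate decomposes the diazo group, the acrylate carbonyl oxygen closes onto the carbenoid, and the resulting 1,3-dipole adds across the aryne set free by fluoride, giving A3.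
- In its favour: three bonds and both heterocycles form in one convergent step from two pre-chlorinated halves. The C4a bromine and the C1 vinyl group of A3 are well placed for the upper ring, and the bromine should steer the aryne orientation the right way.
- Against it: a carbenoid derived from a quinone diazide is strongly stabilised, and the dipole is an aromatic naphthoxide that may simply be O- or C-arylated by the aryne. An ester carbonyl is a weak partner for ylide formation, and the acrylate alkene competes for the carbenoid. Two short-lived intermediates must be generated at matched rates.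
- Decisive point: the cycloaddition sets C1 and C1′ with no reliable handle for enantiocontrol, because the metal is normally no longer bound when the dipole reacts. The C4′ ketone of A3 must still be reduced with face control.
- Comparison: it is stronger on convergence. The chosen strategy offers a stereodefined C1′/C4′ pair from one catalytic step.

**Alternative 3:** Here the C1–C2 bond and the C1–O(C8′) bond are disconnected to the spiro phthalide A7, which already has the complete lower ring and a (Z)-iodovinyl dioxolane on C4a. In the forward step iodine–lithium exchange gives a C2 vinyllithium that attacks the lactone carbonyl, and acid then closes the ketal, giving A6.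
- In its favour: the C4–C4a bond exists from the start, so no halogen–metal exchange next to a protected phenol is needed. Upper ring and ketal close in one operation, and the lower epoxide and carbinol are already in place.
- Against it: the alternative does not say how the spiro centre C1′ and C4′ of A7 are made as one enantiomer; the central problem is only moved into a longer, more linear precursor synthesis. The vinyllithium must form in the presence of a free phenol, an epoxide and a lactone. The C4 dioxolane and two methoxymethyl ethers must finally be removed with acid from a bis-epoxide.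
- Comparison: the ring-closing logic is the mirror image in polarity of steps 9, 10 and 14 of the chosen route and saves one operation there. The chosen route is stronger where it matters: it creates C1′ and C4′ and ends with a fluoride-only deprotection.

Key step: step 8

Remark on locants: target locants (C1–C8a, C1′–C8a′) are used for all compounds from 14 onwards; compounds 3–12 are named as isobenzofuran-1(3H)-ones (phthalides), where phthalide C1 becomes target C1, phthalide C3 becomes C1′, and phthalide C7, C6, C5 become C4a, C5, C6.

Assumption on the catalyst: the sense of induction of the oxazaborolidinium catalyst is taken from its usual transition-state picture for quinones. The (S)-catalyst is written; its mirror image is to be used if the first adduct proves to be the antipode.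

Remark on starting materials: 1, 2, 7, 13 and 16 are catalogue chemicals.

## Route

Step 1
Reactants: 1 4-chloro-3-methoxybenzoic acid; 2 formaldehyde
Product: 3 5-chloro-6-methoxyisobenzofuran-1(3H)-one
Conditions: 37% aq. CH2O, conc. HCl, AcOH, 85 °C
Reagents that add atoms: none
Why: Blanc-type chloromethylation followed by lactonisation; the methoxy group sends the one-carbon electrophile para to itself (the only activated position not flanked on both sides) and the neighbouring carboxylic acid closes the γ-lactone; the methyl ether is used instead of the free phenol because a phenol can divert formaldehyde to the crowded ortho position.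

Step 2
Reactants: 3 5-chloro-6-methoxyisobenzofuran-1(3H)-one
Product: 4 5-chloro-6-hydroxyisobenzofuran-1(3H)-one
Conditions: BBr3, CH2Cl2, −78 → 0 °C; then aq. NaHCO3
Reagents that add atoms: none
Why: Lewis-acid cleavage of an aryl methyl ether; any benzylic C–O opening of the lactone is undone on aqueous work-up because a 2-(bromomethyl)benzoate relactonises.

Step 3
Reactants: 4 5-chloro-6-hydroxyisobenzofuran-1(3H)-one
Product: 5 7-bromo-5-chloro-6-hydroxyisobenzofuran-1(3H)-one
Conditions: Br2, NaOAc, AcOH, rt
Reagents that add atoms: bromine, BrBr
Why: Electrophilic aromatic bromination of a phenol that has a single open ortho position (the other is chlorinated, the para position is a ring-fusion carbon), so the future C4a bromine enters without a regiochemical choice.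

Step 4
Reactants: 5 7-bromo-5-chloro-6-hydroxyisobenzofuran-1(3H)-one
Product: 6 7-bromo-5-chloro-6-(triisopropylsilyloxy)isobenzofuran-1(3H)-one
Conditions: i-Pr3SiOTf, 2,6-lutidine, CH2Cl2, 0 °C → rt
Reagents that add atoms: triisopropylsilyl trifluoromethanesulfonate, CC(C)[Si](OS(=O)(=O)C(F)(F)F)(C(C)C)C(C)C
Why: Silylation of a hindered, acidic phenol with a silyl triflate; the bulky silyl ether is chosen because it survives base, peracid and mild acid, resists migration to an ortho-lithiated carbon, and falls to fluoride at the end.

Step 5
Reactants: 7 1,1,3,3-tetramethoxypropane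
Product: 8 (E)-3-methoxyprop-2-enal
Conditions: H2O (1 equiv), p-TsOH·H2O (cat.), 50 °C, then distillation
Reagents that add atoms: water, O
Why: Acid-catalysed hydrolysis of one acetal and loss of methanol from the other give the vinylogous methyl formate, whose (E)-isomer is the stable one; a known preparation of this three-carbon electrophile.

Step 6
Reactants: 6 7-bromo-5-chloro-6-(triisopropylsilyloxy)isobenzofuran-1(3H)-one; 8 (E)-3-methoxyprop-2-enal
Product: 11 7-bromo-5-chloro-3-[(E)-3-oxoprop-1-en-1-yl]-6-(triisopropylsilyloxy)isobenzofuran-1(3H)-one (racemic), via lithium enolate of the phthalide 9 (not isolated), via aldol adduct 10 (not isolated)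
Conditions: LiN(i-Pr)2 (1.1 equiv), THF, −78 °C, 5 min; 8 (1.5 equiv), −78 °C; then 1 M HCl, THF, 0 °C → rt
Reagents that add atoms: water, O
Why: Aldol addition of the phthalide enolate (formed cold and trapped at once to suppress self-condensation) to the aldehyde of 8, then acid-induced allylic transposition of the γ-methoxy allylic alcohol (ionisation to the methoxy-stabilised allyl cation, capture by water, loss of methanol) to the conjugated (E)-enal; a conjugate addition–elimination pathway would give the same product.

Step 7
Reactants: 11 7-bromo-5-chloro-3-[(E)-3-oxoprop-1-en-1-yl]-6-(triisopropylsilyloxy)isobenzofuran-1(3H)-one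
Product: 12 (3Z)-7-bromo-3-[(2E)-3-(tert-butyldimethylsilyloxy)prop-2-en-1-ylidene]-5-chloro-6-(triisopropylsilyloxy)isobenzofuran-1(3H)-one
Conditions: t-BuMe2SiOTf (1.3 equiv), Et3N (2.5 equiv), CH2Cl2, −78 → −20 °C
Reagents that add atoms: tert-butyldimethylsilyl trifluoromethanesulfonate, CC(C)(C)[Si](C)(C)OS(=O)(=O)C(F)(F)F
Why: Soft enolisation: O-silylation of the s-trans enal and γ-deprotonation at the acidic phthalide C–H give the (E)-silyl dienol ether, and the new exocyclic double bond forms with the small lactone oxygen cis to the chain (Z), the rotamer favoured by allylic strain and the thermodynamically preferred alkylidene phthalide geometry; any (E)-alkylidene isomer has the aryl ring inside the diene, cannot reach the s-cis conformation and is a spectator in step 8.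

Step 8
Reactants: 12 (3Z)-7-bromo-3-[(2E)-3-(tert-butyldimethylsilyloxy)prop-2-en-1-ylidene]-5-chloro-6-(triisopropylsilyloxy)isobenzofuran-1(3H)-one; 13 2-chloro-1,4-benzoquinone
Product: 15 (1S,4′R)-4-bromo-4′-(tert-butyldimethylsilyloxy)-6,6′-dichloro-5′,8′-dihydroxy-5-(triisopropylsilyloxy)-3H,4′H-spiro[isobenzofuran-1,1′-naphthalen]-3-one, via endo enedione cycloadduct 14 (not isolated)
Conditions: (S)-3,3-diphenyl-1-(2-methylphenyl)tetrahydro-1H,3H-pyrrolo[1,2-c][1,3,2]oxazaborole (20 mol %) protonated with (CF3SO2)2NH (20 mol %), 13 (1.3 equiv), CH2Cl2, −78 °C; then Et3N (0.5 equiv), −78 → −20 °C; used at once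
Reagents that add atoms: none
Why: The protonated oxazaborolidine binds a quinone carbonyl through boron and lowers the LUMO of the unsubstituted double bond, which reacts in preference to the chlorinated one; the closest known reaction type is the oxazaborolidinium-catalysed Diels–Alder reaction of 1,4-benzoquinones with 1-silyloxy-1,3-dienes. The addition is a concerted but asynchronous [4+2] cycloaddition in which both new bonds (C1′–C8a′ and C4′–C4a′) form between the two components, so the lower carbocycle is closed by intermolecular cycloaddition and not by cyclisation of a tether. The C4′ silyloxy group makes C1′ the nucleophilic terminus, and C1′ should bond to the quinone carbon β to the carbonyl flanked by C–Cl: that carbonyl is the stronger acceptor because the other one is a vinylogous acid chloride weakened by chlorine lone-pair donation (the orientation that acid-promoted conjugate additions to chlorobenzoquinone also follow), and boron coordination at it reinforces the bias, which places chlorine next to C5′. Suprafacial addition to the (Z),(E)-diene puts the two outside groups, the aryl carbon C8 on C1′ and the silyloxy group on C4′, cis on the new ring, so the lactone oxygen is trans to the C4′ oxygen as in the target. The absolute configuration follows from the quinone face left open by the catalyst combined with the endo arrangement; because the ring-fusion stereocentres vanish on enolisation, an exo pathway would give the enantiomer, so endo selectivity matters as much as facial selectivity, and the small in-plane lactone oxygen as the only inside substituent keeps the s-cis diene and the endo transition state accessible. The primary adduct 14 is enolised cold with a catalytic amine, where O-protonation to the aromatic hydroquinone should outrun β-elimination of the C1′ carboxylate or the C4′ silyloxy group. The selectivities required are therefore site (unsubstituted double bond), orientation (chlorine-biased quinone), endo and quinone-face selectivity (catalyst), and relative configuration (diene geometry).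

Step 9
Reactants: 15 spiro phthalide hydroquinone; 16 3,3,3-triethoxyprop-1-yne
Product: 18 lactol of 15 (lactone C=O converted into C(OH)–C≡C–C(OEt)3; both epimers at C1), via lithium triethoxypropynide 17 (not isolated)
Conditions: 16 (5 equiv), n-BuLi (4.8 equiv), THF, −78 °C; then 15, −78 → −40 °C; aq. NH4Cl at −40 °C
Reagents that add atoms: none
Why: 1,2-Addition of a lithium acetylide to a lactone, stopping at the lactolate because the tetrahedral intermediate of a 3,3-disubstituted phthalide does not collapse in the cold; two equivalents are consumed by the phenols, the ortho ester masks the propiolate so that the nucleophile is fully reactive and the adduct carries no Michael acceptor, and the low temperature keeps the C8′ phenoxide from expelling the benzylic carboxylate.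

Step 10
Reactants: 18 lactol
Product: 19 bridged ketal with C1–C≡C–CO2Et, C4a–Br, C5–OTIPS, C6–Cl, C6′–Cl, free C5′–OH, C2′=C3′ and C4′–OTBS syn to C8
Conditions: pyridinium p-toluenesulfonate (20 mol %), CH2Cl2, 0 °C → rt
Reagents that add atoms: none
Why: Acid-catalysed ketalisation: loss of the lactol hydroxyl gives a benzylic oxocarbenium ion at C1 that is captured by the peri C8′ phenol in a 6-exo closure of the dioxin ring; the bicyclo[3.2.1] geometry allows only one configuration at C1, dictated by C1′; the water released hydrolyses the ortho ester to the ethyl ester, and the mildest acid that turns over is used because the lower ring is still a 1,4-dihydronaphthalene.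

Step 11
Reactants: 19 bridged ketal phenol
Product: 20 C5′-O-triisopropylsilyl ether of 19
Conditions: i-Pr3SiOTf, 2,6-lutidine, CH2Cl2, 0 °C → rt
Reagents that add atoms: triisopropylsilyl trifluoromethanesulfonate, CC(C)[Si](OS(=O)(=O)C(F)(F)F)(C(C)C)C(C)C
Why: Silylation of the only remaining hydroxyl; the oxidisable para-alkoxyphenol is masked before any oxidant is used, and no selection between phenols is needed because C8′–O is already part of the ketal.

Step 12
Reactants: 20 silylated bridged ketal
Product: 21 C2′–C3′ epoxide of 20, epoxide syn to the bridging oxygen and trans to C4′–OTBS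
Conditions: mCPBA (3 equiv), NaHCO3, CH2Cl2, 0 °C → rt
Reagents that add atoms: mCPBA, O=C(OO)c1cccc(Cl)c1
Why: Prilezhaev epoxidation of the only alkene that a peracid can attack (the alkynoate is inert); the reagent approaches the convex face of the roof, syn to the bridging oxygen and anti to both the pseudoaxial C4′ silyl ether and the upper arene on C1′, which sets C2′ and C3′ as in the target; the two allylic oxygens slow the reaction, so excess peracid is foreseen, and the 1,4-dihydronaphthalene is removed before the organolithium step.

Step 13
Reactants: 21 epoxy alkynoate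
Product: 22 (Z)-enoate: C1–CH=CH–CO2Et with cis geometry, otherwise as 21
Conditions: H2 (1 atm), Pd/CaCO3 poisoned with Pb(OAc)2, quinoline, EtOAc, rt
Reagents that add atoms: none
Why: Cis semi-hydrogenation of an alkyne on a poisoned palladium surface; aryl bromide, aryl chlorides, epoxide and silyl ethers are untouched, and the (Z)-geometry holds the ester carbonyl next to C4a.

Step 14
Reactants: 22 (Z)-enoate
Product: 24 bridged enone (C4 ketone bonded to C4a; C2=C3; lower epoxide; three silyl ethers), via C4a aryllithium 23 (not isolated)
Conditions: t-BuLi (2.1 equiv), THF/Et2O, −100 → −78 °C; aq. NH4Cl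
Reagents that add atoms: none
Why: Parham cyclisation: bromine–lithium exchange at −100 °C is faster than addition of t-BuLi to the ester, and the C4a aryllithium attacks the ester carbonyl in a 6-exo-trig closure, giving the aryl ketone after loss of ethoxide; the second equivalent of t-BuLi destroys t-BuBr, and the bulky triisopropylsilyl ether ortho to lithium makes a 1,3-shift of silicon slow relative to ring closure.

Step 15
Reactants: 24 bridged enone
Product: 25 bis-epoxide: C2–C3 epoxide syn to the bridging oxygen, otherwise as 24
Conditions: t-BuOOH (in decane), 1,8-diazabicyclo[5.4.0]undec-7-ene, CH2Cl2, 0 °C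
Reagents that add atoms: tert-butyl hydroperoxide, CC(C)(C)OO
Why: Weitz–Scheffer nucleophilic epoxidation: the peroxide anion adds to C2 from the convex face, away from the C8′ aryl ether unit that covers the other face, and the enolate closes the ring with loss of tert-butoxide, setting C2 and C3; the lower epoxide and the silyl ethers are inert to the anhydrous conditions.

Step 16
Reactants: 25 tris-silyl bis-epoxide
Product: 26 CNP0289684.3
Conditions: Bu4NF/AcOH (1:1, 5 equiv), THF, 0 °C → rt
Reagents that add atoms: none
Why: Fluoride-mediated cleavage of two aryl silyl ethers and one secondary silyl ether; the acetic acid buffer keeps phenoxide and the C4′ alkoxide from building up, which avoids epoxide migration in the trans epoxy alcohol and base-induced opening of the epoxy ketone, and no acid strong enough to open the epoxides or the ketal is present.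

## Compound list

1 | 4-chloro-3-methoxybenzoic acid | COc1cc(C(=O)O)ccc1Cl | starting material
2 | formaldehyde | C=O | starting material
3 | 5-chloro-6-methoxyisobenzofuran-1(3H)-one | COc1cc2C(=O)OCc2cc1Cl | intermediate
4 | 5-chloro-6-hydroxyisobenzofuran-1(3H)-one | Oc1cc2C(=O)OCc2cc1Cl | intermediate
5 | 7-bromo-5-chloro-6-hydroxyisobenzofuran-1(3H)-one | Oc1c(Br)c2C(=O)OCc2cc1Cl | intermediate
6 | 7-bromo-5-chloro-6-(triisopropylsilyloxy)isobenzofuran-1(3H)-one | CC(C)[Si](Oc1c(Br)c2C(=O)OCc2cc1Cl)(C(C)C)C(C)C | intermediate
7 | 1,1,3,3-tetramethoxypropane | COC(OC)CC(OC)OC | starting material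
8 | (E)-3-methoxyprop-2-enal | CO/C=C/C=O | intermediate
9 | lithium enolate (3-lithio form) of 6 | [Li]C1OC(=O)c2c(Br)c(O[Si](C(C)C)(C(C)C)C(C)C)c(Cl)cc12 | intermediate (not isolated)
10 | 7-bromo-5-chloro-3-[(E)-1-hydroxy-3-methoxyprop-2-en-1-yl]-6-(triisopropylsilyloxy)isobenzofuran-1(3H)-one, diastereomer mixture | CO/C=C/C(O)C1OC(=O)c2c(Br)c(O[Si](C(C)C)(C(C)C)C(C)C)c(Cl)cc12 | intermediate (not isolated)
11 | 7-bromo-5-chloro-3-[(E)-3-oxoprop-1-en-1-yl]-6-(triisopropylsilyloxy)isobenzofuran-1(3H)-one, racemic | O=C/C=C/C1OC(=O)c2c(Br)c(O[Si](C(C)C)(C(C)C)C(C)C)c(Cl)cc12 | intermediate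
12 | (3Z)-7-bromo-3-[(2E)-3-(tert-butyldimethylsilyloxy)prop-2-en-1-ylidene]-5-chloro-6-(triisopropylsilyloxy)isobenzofuran-1(3H)-one | O=C1O/C(=C\C=C\O[Si](C)(C)C(C)(C)C)c2cc(Cl)c(O[Si](C(C)C)(C(C)C)C(C)C)c(Br)c12 | intermediate
13 | 2-chloro-1,4-benzoquinone | O=C1C=CC(=O)C(Cl)=C1 | starting material
14 | endo cycloadduct, cis-fused 4a′,8a′-dihydro-5′,8′-dione form of 15 (ring-fusion hydrogens trans to the C1′ aryl group and to C4′–OTBS) | O=C1O[C@@]2(C=C[C@@H](O[Si](C)(C)C(C)(C)C)[C@H]3C(=O)C(Cl)=CC(=O)[C@H]32)c2cc(Cl)c(O[Si](C(C)C)(C(C)C)C(C)C)c(Br)c12 | intermediate (not isolated)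
15 | (1S,4′R)-4-bromo-4′-(tert-butyldimethylsilyloxy)-6,6′-dichloro-5′,8′-dihydroxy-5-(triisopropylsilyloxy)-3H,4′H-spiro[isobenzofuran-1,1′-naphthalen]-3-one; in target locants (1′S,4′R), C4′–OTBS cis to C8, bromine on C4a | O=C1O[C@@]2(C=C[C@@H](O[Si](C)(C)C(C)(C)C)c3c(O)c(Cl)cc(O)c32)c2cc(Cl)c(O[Si](C(C)C)(C(C)C)C(C)C)c(Br)c12 | intermediate
16 | 3,3,3-triethoxyprop-1-yne | C#CC(OCC)(OCC)OCC | starting material
17 | lithium 3,3,3-triethoxyprop-1-yn-1-ide | [Li]C#CC(OCC)(OCC)OCC | intermediate (not isolated)
18 | lactol of 15: C1 bears OH and C≡C–C(OEt)3, both C1 epimers | CCOC(OCC)(OCC)C#CC1(O)O[C@@]2(C=C[C@@H](O[Si](C)(C)C(C)(C)C)c3c(O)c(Cl)cc(O)c32)c2cc(Cl)c(O[Si](C(C)C)(C(C)C)C(C)C)c(Br)c12 | intermediate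
19 | bridged ketal (C1–O–C8′ and C1–O–C1′, bridgeheads as in the target) with C1–C≡C–CO2Et, C4a–Br, C5–OTIPS, C6–Cl, C6′–Cl, free C5′–OH, C2′=C3′, C4′–OTBS syn to C8 | Brc1c(O[Si](C(C)C)(C(C)C)C(C)C)c(Cl)cc2c1[C@@]1(Oc3cc(Cl)c(O)c4c3[C@]2(O1)C=C[C@H]4O[Si](C)(C)C(C)(C)C)C#CC(=O)OCC | intermediate
20 | C5′-O-triisopropylsilyl ether of 19 | Brc1c(O[Si](C(C)C)(C(C)C)C(C)C)c(Cl)cc2c1[C@@]1(Oc3cc(Cl)c(O[Si](C(C)C)(C(C)C)C(C)C)c4c3[C@]2(O1)C=C[C@H]4O[Si](C)(C)C(C)(C)C)C#CC(=O)OCC | intermediate
21 | C2′–C3′ epoxide of 20, epoxide syn to the bridging oxygen, trans to C4′–OTBS | Brc1c(O[Si](C(C)C)(C(C)C)C(C)C)c(Cl)cc2c1[C@@]1(Oc3cc(Cl)c(O[Si](C(C)C)(C(C)C)C(C)C)c4c3[C@]2(O1)[C@@H]1O[C@@H]1[C@H]4O[Si](C)(C)C(C)(C)C)C#CC(=O)OCC | intermediate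
22 | (Z)-enoate from 21 (C1–CH=CH–CO2Et, cis) | Brc1c(O[Si](C(C)C)(C(C)C)C(C)C)c(Cl)cc2c1[C@@]1(Oc3cc(Cl)c(O[Si](C(C)C)(C(C)C)C(C)C)c4c3[C@]2(O1)[C@@H]1O[C@@H]1[C@H]4O[Si](C)(C)C(C)(C)C)/C=C\C(=O)OCC | intermediate
23 | C4a aryllithium from 22 | [Li]c1c(O[Si](C(C)C)(C(C)C)C(C)C)c(Cl)cc2c1[C@@]1(Oc3cc(Cl)c(O[Si](C(C)C)(C(C)C)C(C)C)c4c3[C@]2(O1)[C@@H]1O[C@@H]1[C@H]4O[Si](C)(C)C(C)(C)C)/C=C\C(=O)OCC | intermediate (not isolated)
24 | bridged enone: C4 ketone, C2=C3, lower epoxide, C5–OTIPS, C5′–OTIPS, C4′–OTBS | O=C1c2c(O[Si](C(C)C)(C(C)C)C(C)C)c(Cl)cc3c2[C@@]2(Oc4cc(Cl)c(O[Si](C(C)C)(C(C)C)C(C)C)c5c4[C@]3(O2)[C@@H]2O[C@@H]2[C@H]5O[Si](C)(C)C(C)(C)C)C=C1 | intermediate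
25 | tris-silyl ether of the target (both epoxides syn to the bridging oxygen) | O=C1c2c(O[Si](C(C)C)(C(C)C)C(C)C)c(Cl)cc3c2[C@@]2(Oc4cc(Cl)c(O[Si](C(C)C)(C(C)C)C(C)C)c5c4[C@]3(O2)[C@@H]2O[C@@H]2[C@H]5O[Si](C)(C)C(C)(C)C)[C@@H]2O[C@H]12 | intermediate
26 | CNP0289684.3 | O=C1c2c(O)c(Cl)cc3c2[C@@]2(Oc4cc(Cl)c(O)c5c4[C@]3(O2)[C@@H]2O[C@@H]2[C@H]5O)[C@@H]2O[C@H]12 | target

## Step count and least certain steps

Total: 16 steps. Longest linear sequence: 15 steps (steps 1–4 and 6–16, from compound 1); step 5 is a one-step side branch.

**Step 8 (key step).**
- Orientation: boron may bind the remote carbonyl, which is the more basic one, and then the carbon next to the C–Cl-flanked carbonyl becomes the electrophilic site, so the orientation could leak or turn over.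
- Mechanism: the silyl dienol ether may add stepwise (Mukaiyama–Michael) with loss of silicon.
- Enantioselectivity: an exo mode would erode it.
- Product stability: the enolised adduct can aromatise by 1,4-elimination of the benzylic carboxylate if it meets acid or base for long.
- Fallback: run the same catalysed cycloaddition of 12 with the symmetrical 1,4-benzoquinone, which has no orientation question, to give the deschloro hydroquinone F1. Carry F1 through the conditions of steps 9 and 10 to the deschloro lactol F2 and the deschloro bridged ketal phenol F3. Chlorinate F3 with N-chlorosuccinimide in CH2Cl2 at 0 °C; the free C5′ phenol has one open ortho position, C6′, so this returns to 19.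

**Step 9.**
- What may go wrong: the C8′ phenoxide sits ortho to the carbon that carries the benzylic carboxylate and may expel it before the acetylide has added, which leads on to aromatisation. The hindered lactone may also add slowly.
- Fallback: mask both phenols of 15 as trimethylsilyl ethers (Me3SiCl, Et3N) to give F4. Add 17 (1.5 equiv) at −78 to −40 °C to give the bis-silylated lactol F5. Treat F5 with pyridinium p-toluenesulfonate in wet CH2Cl2, which strips the aryl trimethylsilyl ethers, hydrolyses the ortho ester and closes the ketal, returning to 19.

**Step 14.**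
- What may go wrong: silicon may shift from the C5 oxygen to the lithiated C4a, the alkyllithium may attack the enoate before exchange, and the aryllithium may be quenched by proton transfer.
- Fallback: convert 22 into the (Z)-Weinreb amide F6 with MeNH(OMe)·HCl and i-PrMgCl at −20 °C. Carry out bromine–magnesium exchange with lithium tributylmagnesate, n-Bu3MgLi, at −78 to −40 °C. The less ionic carbon–magnesium bond does not trigger the silyl shift, and the chelated adduct releases 24 on work-up.

**Step 6.**
- What may go wrong: the phthalide enolate may self-condense or the adduct may revert, and the double bond may wander during the acidic transposition.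
- Fallback: brominate 6 at the lactone CH2 (N-bromosuccinimide, 2,2′-azobis(2-methylpropionitrile), PhCF3, 80 °C) to give F7. Hydrolyse F7 (H2O, THF) to the 3-hydroxyphthalide F8. Add CH2=CHMgBr (2.2 equiv, THF, −78 → 0 °C, then 1 M HCl) to give the 3-vinylphthalide F9. Cross-metathesise F9 with crotonaldehyde using the second-generation Hoveyda–Grubbs catalyst, (H2IMes)Cl2Ru=CH(2-i-PrO-C6H4), in CH2Cl2 at 40 °C, which returns to 11.

## Further compounds

F1 | step 8 | deschloro analogue of 15 (C6′–H), spiro phthalide hydroquinone | O=C1O[C@@]2(C=C[C@@H](O[Si](C)(C)C(C)(C)C)c3c(O)ccc(O)c32)c2cc(Cl)c(O[Si](C(C)C)(C(C)C)C(C)C)c(Br)c12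
F2 | step 8 | deschloro analogue of lactol 18 | CCOC(OCC)(OCC)C#CC1(O)O[C@@]2(C=C[C@@H](O[Si](C)(C)C(C)(C)C)c3c(O)ccc(O)c32)c2cc(Cl)c(O[Si](C(C)C)(C(C)C)C(C)C)c(Br)c12
F3 | step 8 | deschloro analogue of bridged ketal phenol 19 (C6′–H) | Brc1c(O[Si](C(C)C)(C(C)C)C(C)C)c(Cl)cc2c1[C@@]1(Oc3ccc(O)c4c3[C@]2(O1)C=C[C@H]4O[Si](C)(C)C(C)(C)C)C#CC(=O)OCC
F4 | step 9 | C5′,C8′-bis(trimethylsilyl) ether of 15 | O=C1O[C@@]2(C=C[C@@H](O[Si](C)(C)C(C)(C)C)c3c(O[Si](C)(C)C)c(Cl)cc(O[Si](C)(C)C)c32)c2cc(Cl)c(O[Si](C(C)C)(C(C)C)C(C)C)c(Br)c12
F5 | step 9 | C5′,C8′-bis(trimethylsilyl) ether of lactol 18 | CCOC(OCC)(OCC)C#CC1(O)O[C@@]2(C=C[C@@H](O[Si](C)(C)C(C)(C)C)c3c(O[Si](C)(C)C)c(Cl)cc(O[Si](C)(C)C)c32)c2cc(Cl)c(O[Si](C(C)C)(C(C)C)C(C)C)c(Br)c12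
F6 | step 14 | (Z)-N-methoxy-N-methyl amide corresponding to ester 22 | Brc1c(O[Si](C(C)C)(C(C)C)C(C)C)c(Cl)cc2c1[C@@]1(Oc3cc(Cl)c(O[Si](C(C)C)(C(C)C)C(C)C)c4c3[C@]2(O1)[C@@H]1O[C@@H]1[C@H]4O[Si](C)(C)C(C)(C)C)/C=C\C(=O)N(C)OC
F7 | step 6 | 3,7-dibromo-5-chloro-6-(triisopropylsilyloxy)isobenzofuran-1(3H)-one, racemic | CC(C)[Si](Oc1c(Br)c2C(=O)OC(Br)c2cc1Cl)(C(C)C)C(C)C
F8 | step 6 | 7-bromo-5-chloro-3-hydroxy-6-(triisopropylsilyloxy)isobenzofuran-1(3H)-one, racemic | CC(C)[Si](Oc1c(Br)c2C(=O)OC(O)c2cc1Cl)(C(C)C)C(C)C
F9 | step 6 | 7-bromo-5-chloro-3-ethenyl-6-(triisopropylsilyloxy)isobenzofuran-1(3H)-one, racemic | C=CC1OC(=O)c2c(Br)c(O[Si](C(C)C)(C(C)C)C(C)C)c(Cl)cc12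
A1 | alternative 1 | dechloro bridged bis-enone diketone with both phenols free | O=C1c2c(O)ccc3c2[C@@]2(Oc4ccc(O)c5c4[C@]3(O2)C=CC5=O)C=C1
A2 | alternative 1 | C1/C1′ endoperoxide of the dechloro bis-enone with C1–C8′ and C1′–C8 bonds | O=C1C=C[C@]26OO[C@@]3(C=CC(=O)c4c(O)ccc2c43)c2ccc(O)c1c26
A3 | alternative 2 | bridged ketal with lower enone, vinyl on the ketal carbon and bromine on C4a | Brc1c(OCOC)c(Cl)cc2c1[C@@]1(Oc3cc(Cl)c(OCOC)c4c3[C@]2(O1)C=CC4=O)C=C
A4 | alternative 2 | 6-chloro-8-diazo-4-(methoxymethoxy)-5-oxo-5,8-dihydronaphthalen-1-yl prop-2-enoate (quinone diazide with C8′ acrylate) | [N-]=[N+]=C1C=CC(=O)c2c(OCOC)c(Cl)cc(OC(=O)C=C)c12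
A5 | alternative 2 | 2-bromo-4-chloro-3-(methoxymethoxy)-6-(trimethylsilyl)phenyl trifluoromethanesulfonate (aryne precursor) | Brc1c(OCOC)c(Cl)cc([Si](C)(C)C)c1OS(=O)(=O)C(F)(F)F
A6 | alternative 3 | bridged ketal with upper cyclohexene (C4 as dioxolane) and complete lower ring | C12(OCCO1)c3c(OCOC)c(Cl)cc4c3[C@@]3(Oc5cc(Cl)c(OCOC)c6c5[C@]4(O3)[C@@H]3O[C@@H]3[C@H]6O[Si](C)(C)C(C)(C)C)C=C2
A7 | alternative 3 | spiro phthalide with complete lower ring, free C8′–OH and a 2-[(Z)-2-iodoethenyl]-1,3-dioxolan-2-yl group on C4a | O=C1O[C@@]2([C@@H]3O[C@@H]3[C@@H](O[Si](C)(C)C(C)(C)C)c3c(OCOC)c(Cl)cc(O)c32)c2cc(Cl)c(OCOC)c(C3(OCCO3)/C=C\I)c12
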